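Moracin Q is cut at the C1'–C2' bond of ring B. Ring B is a 3',5'-dihydroxyphenyl ring held on benzofuran C2 through C1', the meta-dioxygenation of an acetate-built ring, so it can be folded from a 3,5,7-trioxoheptanoate whose C7 ketone sits on benzofuran C2. In one operation the chain C2 methylene adds to that ketone and the new ring aromatises to a methyl β-resorcylate; its ester carbon leaves later as CO2. The precursor is a benzofuran-2-yl triketo ester carrying the C4 side-chain ketone as a dioxolane and the C6 hydroxyl as a benzyl ether, made from a 4-bromobenzofuran-2-carboxylate by ketone α-arylation and acylation of a triketide trianion.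

Key step: step 9

Remark: 3-bromo-4,5-dihydroxybenzaldehyde (1) and methyl 3,5-dioxohexanoate (15) are taken as catalogue compounds; 16 is written in its all-keto form although it should exist mainly as enol tautomers, and chain C7 and C2 of 16 become C1' and C2' of 18.

Remark: the Br/O/O triad of 1 maps onto C4/C5/C6 of the benzofuran; its formyl carbon is exchanged for the C7a oxygen (step 3) and C3 is introduced by ortho-formylation (step 4).

Step 1
Reactants: 1 3-bromo-4,5-dihydroxybenzaldehyde
Product: 2 3-bromo-5-hydroxy-4-methoxybenzaldehyde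
Conditions: MeI (1.1 equiv), Li2CO3 (1.5 equiv), DMF, 40 °C
Reagents that add atoms: iodomethane, CI
Why: The 4-OH, para to the formyl group and ortho to bromine, is much the more acidic phenol, so the weak base ionises only this site and the Williamson O-methylation should be regioselective, as in the usual 4-O-monoalkylation of 3,4-dihydroxybenzaldehydes.

Step 2
Reactants: 2 3-bromo-5-hydroxy-4-methoxybenzaldehyde
Product: 3 3-(benzyloxy)-5-bromo-4-methoxybenzaldehyde
Conditions: BnBr (1.1 equiv), K2CO3, DMF, 25 °C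
Reagents that add atoms: benzyl bromide, BrCc1ccccc1
Why: Williamson etherification of the only remaining phenol, with no competing nucleophilic site.

Step 3
Reactants: 3 3-(benzyloxy)-5-bromo-4-methoxybenzaldehyde
Product: 5 3-(benzyloxy)-5-bromo-4-methoxyphenol, via aryl formate 4 (not isolated)
Conditions: mCPBA (1.5 equiv), CH2Cl2, 25 °C; aq. NaHCO3 wash; then K2CO3 (0.2 equiv), MeOH, 25 °C
Reagents that add atoms: 3-chloroperoxybenzoic acid, O=C(OO)c1cccc(Cl)c1
Why: Baeyer–Villiger oxidation in which the alkoxy-substituted aryl group migrates to give the aryl formate, which mild methanolysis cleaves to the phenol while the aryl bromide and benzyl ether are inert to peracid.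

Step 4
Reactants: 5 3-(benzyloxy)-5-bromo-4-methoxyphenol
Product: 7 4-(benzyloxy)-2-bromo-6-hydroxy-3-methoxybenzaldehyde, via hydroxymethylphenol 6 (not isolated)
Conditions: MgCl2 (2 equiv), Et3N (4 equiv), (CH2O)n (6 equiv), MeCN, reflux; aq. HCl work-up
Reagents that add atoms: paraformaldehyde (as formaldehyde), C=O
Why: Magnesium-mediated ortho-formylation (Casnati–Skattebøl), in which the magnesium phenoxide delivers formaldehyde only ortho to oxygen, the ortho carbon para to the benzyloxy group (next to Br) is the more nucleophilic of the two, and the hydroxymethyl intermediate is oxidised in the flask by hydride transfer to a second formaldehyde.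

Step 5
Reactants: 7 4-(benzyloxy)-2-bromo-6-hydroxy-3-methoxybenzaldehyde; 8 ethyl bromoacetate
Product: 11 ethyl 6-(benzyloxy)-4-bromo-5-methoxy-1-benzofuran-2-carboxylate, via aryloxyacetate 9 (not isolated), via hydroxydihydrobenzofuran 10 (not isolated)
Conditions: K2CO3 (3 equiv), DMF, 25 → 110 °C
Reagents that add atoms: none
Why: O-alkylation, intramolecular aldol addition of the ester enolate to the ortho formyl group and dehydration (Rap–Stoermer-type benzofuran synthesis), a sequence that tolerates a bromine next to the aldehyde.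

Step 6
Reactants: 11 ethyl 6-(benzyloxy)-4-bromo-5-methoxy-1-benzofuran-2-carboxylate; 12 3-methylbutan-2-one
Product: 13 ethyl 6-(benzyloxy)-5-methoxy-4-(3-methyl-2-oxobutyl)-1-benzofuran-2-carboxylate
Conditions: 12 (3 equiv), Pd(OAc)2 (3 mol %), 2-dicyclohexylphosphino-2'-methylbiphenyl (6 mol %), K3PO4 (2.5 equiv), toluene, 90 °C
Reagents that add atoms: none
Why: Buchwald–Hartwig-type palladium-catalysed α-arylation of a ketone, in which coupling should occur at the unhindered methyl carbon and not at the methine, the doubly ortho-substituted aryl group blocks a second arylation, and the mild phosphate base spares the ethyl ester.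

Step 7
Reactants: 13 ethyl 6-(benzyloxy)-5-methoxy-4-(3-methyl-2-oxobutyl)-1-benzofuran-2-carboxylate
Product: 14 ethyl 6-(benzyloxy)-5-methoxy-4-{[2-(propan-2-yl)-1,3-dioxolan-2-yl]methyl}-1-benzofuran-2-carboxylate
Conditions: Me3SiOCH2CH2OSiMe3 (2 equiv), Me3SiOSO2CF3 (5 mol %), CH2Cl2, −78 → −20 °C; pyridine quench
Reagents that add atoms: 1,2-bis(trimethylsilyloxy)ethane, C[Si](C)(C)OCCO[Si](C)(C)C
Why: Noyori ketalisation, which converts hindered ketones under aprotic conditions that neither transesterify the ester nor touch the benzyl ether and is driven by formation of hexamethyldisiloxane.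

Step 8
Reactants: 14 ethyl 6-(benzyloxy)-5-methoxy-4-{[2-(propan-2-yl)-1,3-dioxolan-2-yl]methyl}-1-benzofuran-2-carboxylate; 15 methyl 3,5-dioxohexanoate
Product: 16 methyl 7-[6-(benzyloxy)-5-methoxy-4-{[2-(propan-2-yl)-1,3-dioxolan-2-yl]methyl}-1-benzofuran-2-yl]-3,5,7-trioxoheptanoate
Conditions: 15 (2.2 equiv), LiN(i-Pr)2 (7 equiv), THF, 0 °C; then 14, −78 → 0 °C; AcOH quench
Reagents that add atoms: none
Why: Claisen acylation of a polyanion, in which only the terminal C6 carbanion of the trianion is strongly nucleophilic and attacks the ethyl ester, the excess trianion takes up the proton of the new β-diketone, and the ketal and benzyl ether offer no acidic or electrophilic site.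

Step 9
Reactants: 16 methyl 7-[6-(benzyloxy)-5-methoxy-4-{[2-(propan-2-yl)-1,3-dioxolan-2-yl]methyl}-1-benzofuran-2-yl]-3,5,7-trioxoheptanoate
Product: 18 methyl 2-[6-(benzyloxy)-5-methoxy-4-{[2-(propan-2-yl)-1,3-dioxolan-2-yl]methyl}-1-benzofuran-2-yl]-4,6-dihydroxybenzoate, via aldol adduct 17 (not isolated)
Conditions: KOH (1 M aq.), MeOH, 0 → 25 °C, N2; then AcOH to pH 5
Reagents that add atoms: none
Why: In aqueous hydroxide the triketo ester is held as its enolates, and the enolate carbon at chain C2 (between the C3 ketone and the ester) adds to the C7 carbonyl on benzofuran C2 to form the C1'–C2' bond, after which the β-hydroxy diketone 17 loses water and enolises twice to the aromatic ring. The closest known reaction is the base-mediated aldol cyclisation of 7-aryl-3,5,7-trioxoheptanoates to 6-aryl-β-resorcylates. Ring B closes as a six-membered carbocycle in a 6-(enolendo)-exo-trig aldol. No stereocentre remains, because the two formed in 17 vanish on aromatisation. The step needs the aldol mode to win over Claisen closure (chain C6 onto the ester, giving an acylphloroglucinol) and over lactonisation to a 4-hydroxy-2-pyrone. Water with a non-chelating potassium counter-ion leaves the ester unactivated, the aryl ketone cannot enolise towards the benzofuran and so stays the best electrophile, and irreversible aromatisation drains the aldol equilibrium, while the dioxolane and benzyl ether are inert to base.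

Step 10
Reactants: 18 methyl 2-[6-(benzyloxy)-5-methoxy-4-{[2-(propan-2-yl)-1,3-dioxolan-2-yl]methyl}-1-benzofuran-2-yl]-4,6-dihydroxybenzoate
Product: 21 1-[6-(benzyloxy)-2-(3,5-dihydroxyphenyl)-5-methoxy-1-benzofuran-4-yl]-3-methylbutan-2-one, via resorcylic acid 19 (not isolated), via keto acid 20 (not isolated)
Conditions: KOH (4 M aq.), 1,4-dioxane, 100 °C, N2; then aq. HCl to pH 1, 80 °C
Reagents that add atoms: water, O
Why: Alkaline hydrolysis of the hindered salicylate-type ester, then acid hydrolysis of the dioxolane and protodecarboxylation of the ortho,para-dihydroxybenzoic acid through ipso protonation of the electron-rich ring, with the benzyl ether shielding ring A from oxidation in hot base.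

Step 11
Reactants: 21 1-[6-(benzyloxy)-2-(3,5-dihydroxyphenyl)-5-methoxy-1-benzofuran-4-yl]-3-methylbutan-2-one
Product: 22 moracin Q
Conditions: H2 (1 atm), 10% Pd/C, EtOAc–MeOH, 25 °C
Reagents that add atoms: none
Why: Catalytic hydrogenolysis of the benzyl aryl ether, which at 1 atm and room temperature should leave the isolated ketone and the 2-arylbenzofuran unreduced if stopped after uptake of one equivalent of H2.

Compound list
1 | 3-bromo-4,5-dihydroxybenzaldehyde | O=Cc1cc(O)c(O)c(Br)c1 | starting material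
2 | 3-bromo-5-hydroxy-4-methoxybenzaldehyde | COc1c(O)cc(C=O)cc1Br | intermediate
3 | 3-(benzyloxy)-5-bromo-4-methoxybenzaldehyde | COc1c(OCc2ccccc2)cc(C=O)cc1Br | intermediate
4 | 3-(benzyloxy)-5-bromo-4-methoxyphenyl formate (not isolated) | COc1c(OCc2ccccc2)cc(OC=O)cc1Br | intermediate
5 | 3-(benzyloxy)-5-bromo-4-methoxyphenol | COc1c(OCc2ccccc2)cc(O)cc1Br | intermediate
6 | 5-(benzyloxy)-3-bromo-2-(hydroxymethyl)-4-methoxyphenol (not isolated) | COc1c(OCc2ccccc2)cc(O)c(CO)c1Br | intermediate
7 | 4-(benzyloxy)-2-bromo-6-hydroxy-3-methoxybenzaldehyde | COc1c(OCc2ccccc2)cc(O)c(C=O)c1Br | intermediate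
8 | ethyl bromoacetate | CCOC(=O)CBr | starting material
9 | ethyl 2-[5-(benzyloxy)-3-bromo-2-formyl-4-methoxyphenoxy]acetate (not isolated) | CCOC(=O)COc1cc(OCc2ccccc2)c(OC)c(Br)c1C=O | intermediate
10 | ethyl 6-(benzyloxy)-4-bromo-3-hydroxy-5-methoxy-2,3-dihydro-1-benzofuran-2-carboxylate (not isolated; racemic mixture of diastereomers, both stereocentres lost on dehydration) | CCOC(=O)C1Oc2cc(OCc3ccccc3)c(OC)c(Br)c2C1O | intermediate
11 | ethyl 6-(benzyloxy)-4-bromo-5-methoxy-1-benzofuran-2-carboxylate | CCOC(=O)c1cc2c(Br)c(OC)c(OCc3ccccc3)cc2o1 | intermediate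
12 | 3-methylbutan-2-one | CC(=O)C(C)C | starting material
13 | ethyl 6-(benzyloxy)-5-methoxy-4-(3-methyl-2-oxobutyl)-1-benzofuran-2-carboxylate | CCOC(=O)c1cc2c(CC(=O)C(C)C)c(OC)c(OCc3ccccc3)cc2o1 | intermediate
14 | ethyl 6-(benzyloxy)-5-methoxy-4-{[2-(propan-2-yl)-1,3-dioxolan-2-yl]methyl}-1-benzofuran-2-carboxylate | CCOC(=O)c1cc2c(CC3(C(C)C)OCCO3)c(OC)c(OCc3ccccc3)cc2o1 | intermediate
15 | methyl 3,5-dioxohexanoate | COC(=O)CC(=O)CC(C)=O | starting material
16 | methyl 7-[6-(benzyloxy)-5-methoxy-4-{[2-(propan-2-yl)-1,3-dioxolan-2-yl]methyl}-1-benzofuran-2-yl]-3,5,7-trioxoheptanoate (key-step precursor) | COc1c(OCc2ccccc2)cc2oc(C(=O)CC(=O)CC(=O)CC(=O)OC)cc2c1CC1(C(C)C)OCCO1 | intermediate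
17 | methyl 2-[6-(benzyloxy)-5-methoxy-4-{[2-(propan-2-yl)-1,3-dioxolan-2-yl]methyl}-1-benzofuran-2-yl]-2-hydroxy-4,6-dioxocyclohexane-1-carboxylate (not isolated; racemic mixture of diastereomers, both stereocentres lost on aromatisation) | COC(=O)C1C(=O)CC(=O)CC1(O)c1cc2c(CC3(C(C)C)OCCO3)c(OC)c(OCc3ccccc3)cc2o1 | intermediate
18 | methyl 2-[6-(benzyloxy)-5-methoxy-4-{[2-(propan-2-yl)-1,3-dioxolan-2-yl]methyl}-1-benzofuran-2-yl]-4,6-dihydroxybenzoate (key-step product) | COc1c(OCc2ccccc2)cc2oc(-c3cc(O)cc(O)c3C(=O)OC)cc2c1CC1(C(C)C)OCCO1 | intermediate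
19 | 2-[6-(benzyloxy)-5-methoxy-4-{[2-(propan-2-yl)-1,3-dioxolan-2-yl]methyl}-1-benzofuran-2-yl]-4,6-dihydroxybenzoic acid (not isolated) | COc1c(OCc2ccccc2)cc2oc(-c3cc(O)cc(O)c3C(=O)O)cc2c1CC1(C(C)C)OCCO1 | intermediate
20 | 2-[6-(benzyloxy)-5-methoxy-4-(3-methyl-2-oxobutyl)-1-benzofuran-2-yl]-4,6-dihydroxybenzoic acid (not isolated) | COc1c(OCc2ccccc2)cc2oc(-c3cc(O)cc(O)c3C(=O)O)cc2c1CC(=O)C(C)C | intermediate
21 | 1-[6-(benzyloxy)-2-(3,5-dihydroxyphenyl)-5-methoxy-1-benzofuran-4-yl]-3-methylbutan-2-one (6-O-benzylmoracin Q) | COc1c(OCc2ccccc2)cc2oc(-c3cc(O)cc(O)c3)cc2c1CC(=O)C(C)C | intermediate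
22 | moracin Q, 1-[2-(3,5-dihydroxyphenyl)-6-hydroxy-5-methoxy-1-benzofuran-4-yl]-3-methylbutan-2-one (achiral) | COc1c(O)cc2oc(-c3cc(O)cc(O)c3)cc2c1CC(=O)C(C)C | target

Total step count: 11. Longest linear sequence: 11 steps (1 to 22); 8, 12 and 15 enter as purchased building blocks.

Steps most likely to fail

Risk 1, step 9. The polyketone chain may close in the wrong mode (Claisen attack on the ester or lactonisation), or hydroxide may fragment it by retro-Claisen cleavage before the aldol closes. The fallback gives up de novo construction of ring B and joins a finished ring B to the benzofuran. It sets out from 14. Saponification (LiOH, THF–H2O, 25 °C) should give 6-(benzyloxy)-5-methoxy-4-{[2-(propan-2-yl)-1,3-dioxolan-2-yl]methyl}-1-benzofuran-2-carboxylic acid F6. Palladium-catalysed decarboxylative cross-coupling of this heteroaryl acid with 1-bromo-3,5-bis(benzyloxy)benzene (Pd[P(t-Bu)3]2, n-Bu4NCl, Cs2CO3, DMF, 170 °C) should give the tribenzyl ketal 6-(benzyloxy)-2-[3,5-bis(benzyloxy)phenyl]-5-methoxy-4-{[2-(propan-2-yl)-1,3-dioxolan-2-yl]methyl}-1-benzofuran F7. Aqueous HCl in THF should free the ketone as 1-[6-(benzyloxy)-2-[3,5-bis(benzyloxy)phenyl]-5-methoxy-1-benzofuran-4-yl]-3-methylbutan-2-one F8. Hydrogenolysis (H2, 10% Pd/C) removes the three benzyl groups, and the route is rejoined at 22.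

Risk 2, step 8. Formation of the trianion may be incomplete, or proton transfer from the acylated product may return it to the unreactive dianion, so that acylation stalls or the diketo ester self-condenses. The fallback builds the chain in two shorter polyanion steps and sets out from 14. The dianion of pentane-2,4-dione (NaH, then n-BuLi, THF, 0 °C) is acylated at its terminal carbon by 14 to give 1-[6-(benzyloxy)-5-methoxy-4-{[2-(propan-2-yl)-1,3-dioxolan-2-yl]methyl}-1-benzofuran-2-yl]hexane-1,3,5-trione F4. Its trianion (LiN(i-Pr)2, 3.3 equiv, THF, 0 °C) is carboxylated at the terminal methyl with CO2 to give 7-[6-(benzyloxy)-5-methoxy-4-{[2-(propan-2-yl)-1,3-dioxolan-2-yl]methyl}-1-benzofuran-2-yl]-3,5,7-trioxoheptanoic acid F5. Brief treatment with Me3SiCHN2 (toluene–MeOH, 0 °C) esterifies the acid, and the route is rejoined at 16.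

Risk 3, step 6. Oxidative addition at the hindered, electron-rich C4–Br bond may be slow, so that hydrodebromination or attack of the ketone enolate on the ester overtakes the coupling. The fallback installs the side chain stepwise from an allyl group and sets out from 11. Suzuki–Miyaura allylation (allylboronic acid pinacol ester, Pd(PPh3)4, CsF, THF, reflux) should give ethyl 4-allyl-6-(benzyloxy)-5-methoxy-1-benzofuran-2-carboxylate F1. Lemieux–Johnson cleavage (OsO4 cat., NaIO4, 2,6-lutidine, dioxane–H2O) gives ethyl 6-(benzyloxy)-5-methoxy-4-(2-oxoethyl)-1-benzofuran-2-carboxylate F2. Addition of i-PrMgCl in the presence of CeCl3 (THF, −78 °C) to the aldehyde, in preference to the ester, gives racemic ethyl 6-(benzyloxy)-4-(2-hydroxy-3-methylbutyl)-5-methoxy-1-benzofuran-2-carboxylate F3. Dess–Martin oxidation then returns the route at 13.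

Further compounds
F1 | step 6 | ethyl 4-allyl-6-(benzyloxy)-5-methoxy-1-benzofuran-2-carboxylate | CCOC(=O)c1cc2c(CC=C)c(OC)c(OCc3ccccc3)cc2o1
F2 | step 6 | ethyl 6-(benzyloxy)-5-methoxy-4-(2-oxoethyl)-1-benzofuran-2-carboxylate | CCOC(=O)c1cc2c(CC=O)c(OC)c(OCc3ccccc3)cc2o1
F3 | step 6 | ethyl 6-(benzyloxy)-4-(2-hydroxy-3-methylbutyl)-5-methoxy-1-benzofuran-2-carboxylate (racemic) | CCOC(=O)c1cc2c(CC(O)C(C)C)c(OC)c(OCc3ccccc3)cc2o1
F4 | step 8 | 1-[6-(benzyloxy)-5-methoxy-4-{[2-(propan-2-yl)-1,3-dioxolan-2-yl]methyl}-1-benzofuran-2-yl]hexane-1,3,5-trione | CC(=O)CC(=O)CC(=O)c1cc2c(CC3(C(C)C)OCCO3)c(OC)c(OCc3ccccc3)cc2o1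
F5 | step 8 | 7-[6-(benzyloxy)-5-methoxy-4-{[2-(propan-2-yl)-1,3-dioxolan-2-yl]methyl}-1-benzofuran-2-yl]-3,5,7-trioxoheptanoic acid | OC(=O)CC(=O)CC(=O)CC(=O)c1cc2c(CC3(C(C)C)OCCO3)c(OC)c(OCc3ccccc3)cc2o1
F6 | step 9 | 6-(benzyloxy)-5-methoxy-4-{[2-(propan-2-yl)-1,3-dioxolan-2-yl]methyl}-1-benzofuran-2-carboxylic acid | OC(=O)c1cc2c(CC3(C(C)C)OCCO3)c(OC)c(OCc3ccccc3)cc2o1
F7 | step 9 | 6-(benzyloxy)-2-[3,5-bis(benzyloxy)phenyl]-5-methoxy-4-{[2-(propan-2-yl)-1,3-dioxolan-2-yl]methyl}-1-benzofuran | COc1c(OCc2ccccc2)cc2oc(-c3cc(OCc4ccccc4)cc(OCc4ccccc4)c3)cc2c1CC1(C(C)C)OCCO1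
F8 | step 9 | 1-[6-(benzyloxy)-2-[3,5-bis(benzyloxy)phenyl]-5-methoxy-1-benzofuran-4-yl]-3-methylbutan-2-one | COc1c(OCc2ccccc2)cc2oc(-c3cc(OCc4ccccc4)cc(OCc4ccccc4)c3)cc2c1CC(=O)C(C)C
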